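## The problem

The target 30 is a 2H-chromene whose benzene ring is fully substituted. It carries the ring oxygen on C8a, methoxy groups on C8, C7 and C6, a free hydroxyl on C5 and the pyran carbon C4 on C4a. C2 is a quaternary stereocentre (R) with a methyl group and a two-carbon tether to a 1,2,3-trimethylcyclohex-3-ene. In that ring the adjacent stereocentres C1' (quaternary, S) and C2' (S) carry cis methyl groups.

C1' and C2' are neighbours and can be set in one event. C2 is three bonds from C1' across a flexible chain, so neither set can steer the other and each needs its own reagent control.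

Several groups are fragile:
- The arene is a hydroquinone monoether and is easily oxidised to a quinone.
- A 2,2-disubstituted 2H-chromene can lose its C2 configuration by reversible oxa-6π ring opening under heat or light.
- The C3'=C4' alkene can migrate under acid or metal hydrides into the tetrasubstituted position, which would erase C2'.

Only one of five aryl oxygens may end as a free phenol, and at a defined position. The enabling feature is that C5 to C8 with their four oxygens are the skeleton of dimethyl squarate 23, while C8a and C4a are the two carbons of a cyclic enol ether (C6 and C5 of a 3,4-dihydro-2H-pyran). The arene can therefore be grown onto a finished, stereodefined pyran by ring expansion of a 4-alkenylcyclobutenone.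

## Retrosynthesis

**30 from 29.** The C3=C4 alkene is traced back to a C4 silyl ether, chroman 29. The alkene is made last because a 2H-chromene would survive neither the lithiation nor the heating used earlier without risk to C2. The forward step is an acid-induced loss of silanol from an activated benzylic position, mild enough to leave C3'=C4' in place.

**29 from 26.** The C5–C4a bond is cut and C5 is re-joined to C8, which turns the arene into the four-membered ring of cyclobutenone 26. Cuts at the aryl C–O bonds would demand a hexasubstituted benzene with five differentiated oxygens. Here all four carbons C5–C8 and their oxygens come from one reagent, and O5 (free) is told from O8 (methylated) by connectivity. The forward reaction needs outward rotation of the methoxy group in the 4π opening and a silyl ether that tolerates 110 °C.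

**26 from 22 and 23.** The bond between the carbinol carbon and pyran C6 is cut, along with the O–CH3 bond, giving dihydropyran 22 and dimethyl squarate 23. This is the convergent cut of the route. It asks for clean deprotonation of the enol ether at C6, mono-addition to one squarate carbonyl and O-methylation of the tertiary alkoxide. Triisopropylsilyl is chosen on O4 because it withstands t-BuLi better than smaller silyl groups.

**22 from 21, 20, 18 and 19.** The enol ether O1–C6 bond is cut to alkynol 21, the silyl group is removed to give diol 20, and the C4–C5 bond is cut to aldehyde 18 and ethynylmagnesium bromide 19. The usual alternative goes through a dihydropyranone (ynone, oxa-Michael closure, 1,2-reduction, silylation) and needs two more steps. The alkynol route places the C4 oxygen at the right oxidation level from the start. It requires endo-selective addition of a tertiary hydroxyl to a metal vinylidene.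

**18 from 17, 16, 15 and 14.** Aldehyde 18 comes from diol 17. The cyclohexene C3'=C4' bond of 17 is cut to the acyclic diene 16 (ring-closing metathesis). The tertiary carbinol of 16 comes from epoxy alcohol 15, and 15 from the Z-allylic alcohol 14. The epoxidation sets C2 by reagent control, far from C1' and C2'. Metathesis is placed after epoxidation and reduction because by then the chain alkene is gone and only the two ring-forming alkenes remain.

**14 from 13, 12, 7 and 10.** The 1,1-disubstituted alkene of 14 comes from ketone 13, and 13 from amide 12. The C–C bond between the tether and the methyl-bearing alkene carbon is cut to the vinyl group of amide 7 and vinyl iodide 10 (B-alkyl Suzuki–Miyaura coupling). The order is forced twice. Hydroboration must precede creation of the 1,1-disubstituted alkene, which 9-BBN would not spare. The vinyl group must be consumed before metathesis, or it would close a cyclopentene with the prenyl group.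

**7 from 5, 2 and 1.** Amide 7 comes from acid 5. The C1'–C2' bond of 5 is cut by a [3,3] shift to geranyl propanoate 2, made from geraniol 1. One step creates the quaternary centre and its neighbour. The relative configuration comes from enolate geometry and a chair transition state, the absolute configuration from a chiral boron ligand.

**10 from 8.** The Z-iodide comes from but-2-yn-1-ol 8 by hydroxyl-directed hydroalumination and iodination.

## Roads not taken

**Alternative 1:** The cyclohexene is cut at C1'–C2' and C5'–C6'. In the forward direction (3E)-3-methylpenta-1,3-diene A1 and the 2-substituted acrolein A2 would combine in a Diels–Alder reaction under a chiral cationic oxazaborolidine catalyst to give aldehyde A3.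
- Merits: the ring and both of its stereocentres arise in one catalytic step from two small achiral partners. The ketal of A3 already hides the methyl ketone needed for the chain.
- Weak points: the target needs the formyl group cis to the C2' methyl, i.e. formyl endo, whereas 2-substituted acroleins tend to place the formyl group exo. The formyl group must then be reduced to methyl at a neopentyl carbon, which costs two or three steps. The arene and C2 are left unsolved.
- Comparison: for the carbocycle alone this road is clearly shorter than the chosen one, which spends steps 1–3, 6, 7 and 10 and a stoichiometric chiral boron reagent on it. Against that, the chosen plan offers a relative configuration that follows from a chair Claisen transition state and not from an endo/exo preference, and it needs no deoxygenation. Its key step is spent on the harder half of the molecule.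

**Alternative 2:** The pyran is cut at C8a–O1, C4a–C4 and O1–C2. The fluoride-generated aryne A4 would add the aldehyde of enal A5 to give a benzoxete, which opens to an ortho-quinone methide and closes by oxa-6π electrocyclisation to chromene triflate A6.
- Merits: three bonds and the pyran ring form in one step, and on paper this is the shortest route.
- Weak points: C2 is created in the electrocyclisation with no element to control it, so A6 forms with its C2 epimer. The two differ only by a remote relationship and would be hard to separate. The aryne precursor is itself a hexasubstituted benzene. Insertion of arynes into enals is less efficient than into formamides. The triflate must still be cleaved.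
- Comparison: this road wins on step count and convergence. The chosen plan sets against it a C2 centre fixed by asymmetric epoxidation before the arene exists, and an arene pattern that needs no prior synthesis of a substituted benzene. For a single-enantiomer target that outweighs the length.

**Alternative 3:** The pyran is cut at C8a–O1. The tertiary alkoxide of bromide A7 would close onto the aryl bromide under palladium catalysis to give the methoxymethyl ether A8 of the target.
- Merits: C2 is as secure as in the chosen plan. The closure runs below 100 °C and avoids the thermolysis. The end game is a single deprotection.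
- Weak points: the bromide sits between two ortho substituents on a very electron-rich ring and the nucleophile is a tertiary alkoxide, the hardest combination for C–O reductive elimination. The Z-styrene of A7 must be made and kept. The bromoarene carries five differentiated oxygens plus bromine and a vinyl group, and each must be introduced regioselectively.
- Comparison: this road is equal in stereocontrol and gentler in its ring closure. The chosen plan sets against it that the whole substitution pattern of the arene, including the free C5 hydroxyl, comes from one commercial reagent with no protecting group on the ring.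

Key step: step 16

Assumption: the (R,R)-bromoborane of step 2 is taken to induce the sense that gives (2S,3S)-5; if the sense is the reverse, the (S,S)-reagent is used and nothing else changes.

## Steps

Step 1
Reactants: 1 geraniol
Product: 2 (2E)-3,7-dimethylocta-2,6-dien-1-yl propanoate (geranyl propanoate)
Conditions: EtCOCl, pyridine, DMAP (cat.), CH2Cl2, 0 °C → rt
Reagents that add atoms: propanoyl chloride, CCC(=O)Cl
Why: DMAP-catalysed acylation of a primary allylic alcohol; the E alkene is untouched, so geometrically pure geraniol should give geometrically pure ester.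

Step 2
Reactants: 2 geranyl propanoate
Product: 5 (2S,3S)-3-ethenyl-2,3,7-trimethyloct-6-enoic acid, via boron ketene acetal 3 (not isolated), via acyloxyborane 4 (not isolated)
Conditions: pre-formed (R,R)-2-bromo-1,3-bis{[3,5-bis(trifluoromethyl)phenyl]sulfonyl}-4,5-diphenyl-1,3,2-diazaborolidine (1.1 equiv), Et3N, toluene–hexane, −78 °C; then −20 → 4 °C; aqueous work-up
Reagents that add atoms: none
Why: Enantioselective Ireland–Claisen rearrangement of a chiral boron ketene acetal. Et3N in a hydrocarbon medium should give the enolate with its methyl trans to O–B, and the chair transition state with the E-allyl unit then places the C2 and C3 methyl groups syn, which become cis on the later ring. The C2-symmetric bis-sulfonamide on boron shields one enolate face and so should fix the absolute configuration of both centres.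

Step 3
Reactants: 5 Claisen acid
Product: 7 (2S,3S)-3-ethenyl-N-methoxy-N,2,3,7-tetramethyloct-6-enamide, via acid chloride 6 (not isolated)
Conditions: (COCl)2, DMF (cat.), CH2Cl2, 0 °C → rt; then MeNH(OMe)·HCl, pyridine, CH2Cl2, 0 °C → rt
Reagents that add atoms: N,O-dimethylhydroxylamine hydrochloride, CNOC.Cl
Why: Acid chloride formation and amidation give the Weinreb amide. The α-hydrogen lies next to a quaternary carbon and pyridine is the only base, so epimerisation through a ketene should be slow.

Step 4
Reactants: 8 but-2-yn-1-ol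
Product: 10 (2Z)-3-iodobut-2-en-1-ol, via cyclic vinylalanate 9 (not isolated)
Conditions: NaAlH2(OCH2CH2OMe)2, Et2O, 0 °C → rt; EtOAc; then I2, THF, −78 → 0 °C
Reagents that add atoms: iodine, II
Why: Hydroxyl-directed trans-hydroalumination delivers hydride to C2 and holds aluminium on C3 in a five-membered alkoxyalanate. Iodinolysis with retention then gives the Z-iodide.

Step 5
Reactants: 7 Weinreb amide; 10 (2Z)-3-iodobut-2-en-1-ol
Product: 12 (2S,3S)-3-[(3Z)-5-hydroxy-3-methylpent-3-en-1-yl]-N-methoxy-N,2,3,7-tetramethyloct-6-enamide, via B-alkyl-9-BBN adduct 11 (not isolated)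
Conditions: 9-BBN, THF, 0 °C → rt; then 10, PdCl2(dppf) (5 mol%), AsPh3, aq. K3PO4, DMF, rt → 50 °C
Reagents that add atoms: none
Why: 9-BBN should add only to the monosubstituted vinyl group, since the trisubstituted alkene and the hindered amide react far more slowly. The primary alkylborane then undergoes B-alkyl Suzuki–Miyaura coupling with retention of the geometry of 10, giving the Z-trisubstituted allylic alcohol.

Step 6
Reactants: 12 coupled Weinreb amide
Product: 13 (3S,4S)-4-[(3Z)-5-hydroxy-3-methylpent-3-en-1-yl]-3,4,8-trimethylnon-7-en-2-one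
Conditions: MeMgBr (4 equiv), THF, 0 °C → rt; aq. NH4Cl
Reagents that add atoms: methylmagnesium bromide, C[Mg]Br
Why: Grignard addition to an N-methoxy-N-methylamide stops at the chelated tetrahedral intermediate, which releases the ketone only on work-up. Neither over-addition nor epimerisation of the α-centre is expected; one equivalent is consumed by the hydroxyl.

Step 7
Reactants: 13 methyl ketone
Product: 14 (2Z,6S,7R)-3,6,7,8-tetramethyl-6-(4-methylpent-3-en-1-yl)nona-2,8-dien-1-ol
Conditions: Zn, CH2Br2, TiCl4, THF (pre-formed reagent); then 13, CH2Cl2, 0 °C → rt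
Reagents that add atoms: dibromomethane, BrCBr
Why: Lombardo methylenation uses a non-basic titanium–zinc methylene reagent. It converts hindered, enolisable ketones into 1,1-disubstituted alkenes without epimerisation next to the carbonyl and tolerates a free hydroxyl.

Step 8
Reactants: 14 trienol
Product: 15 [(2S,3R)-3-methyl-3-{(3S,4R)-3,4,5-trimethyl-3-(4-methylpent-3-en-1-yl)hex-5-en-1-yl}oxiran-2-yl]methanol
Conditions: Ti(OiPr)4 (10 mol%), L-(+)-diethyl tartrate (12 mol%), t-BuOOH, 4 Å molecular sieves, CH2Cl2, −20 °C
Reagents that add atoms: tert-butyl hydroperoxide, CC(C)(C)OO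
Why: Sharpless asymmetric epoxidation acts only on the allylic alcohol. With L-(+)-tartrate a Z-trisubstituted allylic alcohol of the nerol type should give the (2S,3R)-oxirane, whose C3 becomes C2 of the target. The control comes from the catalyst, not from the remote stereocentres.

Step 9
Reactants: 15 epoxy alcohol
Product: 16 (3R,6S,7R)-3,6,7,8-tetramethyl-6-(4-methylpent-3-en-1-yl)non-8-ene-1,3-diol
Conditions: NaAlH2(OCH2CH2OMe)2, THF, 0 °C → rt; aq. potassium sodium tartrate
Reagents that add atoms: none
Why: Regioselective reductive opening of a 2,3-epoxy alcohol. The alkoxyaluminate delivers hydride intramolecularly to C2, so the C3–O bond and its configuration are kept and the 1,3-diol results.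

Step 10
Reactants: 16 acyclic diol
Product: 17 (3R)-3-methyl-5-[(1S,2S)-1,2,3-trimethylcyclohex-3-en-1-yl]pentane-1,3-diol
Conditions: second-generation Grubbs catalyst RuCl2(=CHPh)(H2IMes)(PCy3) (5–10 mol%), 1,4-benzoquinone (10 mol%), CH2Cl2 (0.01 M), 40 °C
Reagents that add atoms: none
Why: Ring-closing metathesis between the 1,1-disubstituted alkene and the prenyl-type alkene gives the trisubstituted cyclohexene and releases isobutene. No other alkene remains in the molecule and the quaternary centre favours six-ring closure. The stereocentres take no part, and the quinone is added to suppress hydride-induced alkene migration.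

Step 11
Reactants: 17 cyclohexenyl diol
Product: 18 (3R)-3-hydroxy-3-methyl-5-[(1S,2S)-1,2,3-trimethylcyclohex-3-en-1-yl]pentanal
Conditions: TEMPO (10 mol%), PhI(OAc)2, CH2Cl2, rt; used crude
Reagents that add atoms: none
Why: Oxoammonium (TEMPO) oxidation takes a primary alcohol to the aldehyde under near-neutral conditions and leaves the tertiary alcohol and the alkene alone. The β-hydroxy aldehyde is not stored, to avoid retro-aldol cleavage or dehydration.

Step 12
Reactants: 18 hydroxy aldehyde; 19 ethynylmagnesium bromide
Product: 20 (5R)-5-methyl-7-[(1S,2S)-1,2,3-trimethylcyclohex-3-en-1-yl]hept-1-yne-3,5-diol (C3 epimers)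
Conditions: HC≡CMgBr (3 equiv), THF, −78 → 0 °C; aq. NH4Cl
Reagents that add atoms: none
Why: Acetylide addition to the aldehyde after the first equivalent has deprotonated the tertiary hydroxyl. The new carbinol centre forms as a mixture, which is harmless because it becomes the sp2 carbon C4 of the target.

Step 13
Reactants: 20 alkynediol
Product: 21 (3R)-3-methyl-5-[(triisopropylsilyl)oxy]-1-[(1S,2S)-1,2,3-trimethylcyclohex-3-en-1-yl]hept-6-yn-3-ol (C5 epimers)
Conditions: i-Pr3SiCl, imidazole, DMAP (cat.), DMF, rt → 40 °C
Reagents that add atoms: chlorotriisopropylsilane, CC(C)[Si](Cl)(C(C)C)C(C)C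
Why: The bulky silyl chloride silylates the unhindered secondary propargylic hydroxyl and not the tertiary one, which must stay free for ring closure. Triisopropylsilyl is chosen because it resists the later lithiation.

Step 14
Reactants: 21 silyloxy alkynol
Product: 22 triisopropyl{[(2R)-2-methyl-2-{2-[(1S,2S)-1,2,3-trimethylcyclohex-3-en-1-yl]ethyl}-3,4-dihydro-2H-pyran-4-yl]oxy}silane (C4 epimers)
Conditions: W(CO)6 (25 mol%), Et3N, THF, hν (350 nm), 60 °C
Reagents that add atoms: none
Why: Tungsten-carbonyl-mediated cycloisomerisation of an alkynol, as used for glycal synthesis. The terminal alkyne becomes a vinylidene complex, the hydroxyl attacks its metal-bound carbon in the 6-endo sense, and protodemetalation gives the six-membered enol ether. Propargylic silyl ethers are standard in this reaction and C2 is not touched.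

Step 15
Reactants: 22 silyloxy dihydropyran; 23 dimethyl squarate
Product: 26 2,3,4-trimethoxy-4-[(2R)-2-methyl-4-[(triisopropylsilyl)oxy]-2-{2-[(1S,2S)-1,2,3-trimethylcyclohex-3-en-1-yl]ethyl}-3,4-dihydro-2H-pyran-6-yl]cyclobut-2-en-1-one (epimers at the carbinol carbon), via 6-lithiodihydropyran 24 (not isolated), via lithium alkoxide 25 (not isolated)
Conditions: t-BuLi (1.5 equiv), THF–pentane, −78 → 0 °C; cannulate into 23 (1.5 equiv), THF, −78 °C; then MeOTf, −78 → 0 °C; Et3N-deactivated silica
Reagents that add atoms: methyl trifluoromethanesulfonate, COS(=O)(=O)C(F)(F)F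
Why: Cyclic enol ethers are deprotonated by t-BuLi at the oxygen-bearing vinylic carbon, as in C1 lithiation of silylated glycals. The vinyllithium adds 1,2 to one carbonyl of the squarate ester, and the tertiary lithium alkoxide is O-methylated in the same flask by the triflate. The carbinol centre forms as a mixture and is destroyed in step 16.

Step 16
Reactants: 26 4-methoxycyclobutenone
Product: 29 (2R)-6,7,8-trimethoxy-2-methyl-4-[(triisopropylsilyl)oxy]-2-{2-[(1S,2S)-1,2,3-trimethylcyclohex-3-en-1-yl]ethyl}-3,4-dihydro-2H-chromen-5-ol (C4 epimers), via dienylketene 27 (not isolated), via cyclohexadienone 28 (not isolated)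
Conditions: toluene (degassed, 0.02 M), 110 °C, argon, dark
Reagents that add atoms: none
Why: Heat opens the cyclobutenone by conrotatory 4π cleavage of the bond between the carbonyl carbon and the carbinol carbon; the methoxy group on that carbon, the stronger donor, rotates outward and so turns the dihydropyranyl group inward, toward the ketene carbon of 27. The (Z)-dienylketene then closes the new six-membered carbocycle by disrotatory 6π electrocyclisation between the ketene carbon and C5 of the pyran (the later C5–C4a bond), giving dienone 28, and a proton shift from C4a to the carbonyl oxygen aromatises it to 29. This is the thermal ring expansion of 4-alkenyl-4-alkoxycyclobutenones from squarate esters to monoprotected hydroquinones (Moore rearrangement), which is known for adducts of α-lithiated cyclic enol ethers. No lasting stereocentre is created: C4a of 28 becomes aromatic and the carbinol centre of 26 disappears, so all diastereomers of 26 converge on the two C4 epimers of 29, while C2, C1' and C2' are spectators. Two selectivities are needed: torquoselectivity, secured by the donor oxygen on the carbinol carbon, and the placing of the free hydroxyl at C5 and the methyl ether at C8, which follows from connectivity because the ketene oxygen becomes O5 and the methylated carbinol oxygen becomes O8. Neutral, dilute, oxygen-free conditions are chosen to spare the silyl ether, which turns from allylic to benzylic, and the oxidation-prone hydroquinone monoether.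

Step 17
Reactants: 29 4-silyloxychroman-5-ol
Product: 30 (2R)-6,7,8-trimethoxy-2-methyl-2-{2-[(1S,2S)-1,2,3-trimethylcyclohex-3-en-1-yl]ethyl}-2H-chromen-5-ol
Conditions: p-TsOH·H2O (10 mol%), toluene, 40 °C, argon, dark
Reagents that add atoms: none
Why: Acid-promoted E1 elimination. The benzylic C4–O bond ionises with strong help from the ortho hydroxyl, the ortho ring oxygen and the para methoxy group, and loss of a C3 proton gives the conjugated chromene. Catalytic sulfonic acid at 40 °C should leave the isolated trisubstituted alkene in place, and both C4 epimers give the same product.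

## Compound list

1 | geraniol, (2E)-3,7-dimethylocta-2,6-dien-1-ol | CC(C)=CCC/C(C)=C/CO | starting material
2 | geranyl propanoate, (2E)-3,7-dimethylocta-2,6-dien-1-yl propanoate | CCC(=O)OC/C=C(\C)CCC=C(C)C | intermediate
3 | boron ketene acetal: (4R,5R)-2-{[1-(geranyloxy)prop-1-en-1-yl]oxy}-1,3-bis{[3,5-bis(trifluoromethyl)phenyl]sulfonyl}-4,5-diphenyl-1,3,2-diazaborolidine, enolate methyl cis to the geranyloxy oxygen | C/C=C(\OC/C=C(\C)CCC=C(C)C)OB1N(S(=O)(=O)c2cc(cc(c2)C(F)(F)F)C(F)(F)F)[C@H](c2ccccc2)[C@@H](c2ccccc2)N1S(=O)(=O)c1cc(cc(c1)C(F)(F)F)C(F)(F)F | intermediate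
4 | acyloxyborane: (4R,5R)-1,3-bis{[3,5-bis(trifluoromethyl)phenyl]sulfonyl}-4,5-diphenyl-1,3,2-diazaborolidin-2-yl (2S,3S)-3-ethenyl-2,3,7-trimethyloct-6-enoate | O=C(OB1N(S(=O)(=O)c2cc(cc(c2)C(F)(F)F)C(F)(F)F)[C@H](c2ccccc2)[C@@H](c2ccccc2)N1S(=O)(=O)c1cc(cc(c1)C(F)(F)F)C(F)(F)F)[C@@H](C)[C@](C)(C=C)CCC=C(C)C | intermediate
5 | (2S,3S)-3-ethenyl-2,3,7-trimethyloct-6-enoic acid | OC(=O)[C@@H](C)[C@](C)(C=C)CCC=C(C)C | intermediate
6 | (2S,3S)-3-ethenyl-2,3,7-trimethyloct-6-enoyl chloride | ClC(=O)[C@@H](C)[C@](C)(C=C)CCC=C(C)C | intermediate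
7 | (2S,3S)-3-ethenyl-N-methoxy-N,2,3,7-tetramethyloct-6-enamide | CON(C)C(=O)[C@@H](C)[C@](C)(C=C)CCC=C(C)C | intermediate
8 | but-2-yn-1-ol | CC#CCO | starting material
9 | sodium 2,2-bis(2-methoxyethoxy)-3-methyl-2,5-dihydro-1,2-oxaaluminol-2-uide (cyclic Z-vinylalanate) | CC1=CCO[Al-]1(OCCOC)OCCOC.[Na+] | intermediate
10 | (2Z)-3-iodobut-2-en-1-ol | C/C(I)=C/CO | intermediate
11 | (2S,3R)-3-[2-(9-borabicyclo[3.3.1]nonan-9-yl)ethyl]-N-methoxy-N,2,3,7-tetramethyloct-6-enamide | CON(C)C(=O)[C@@H](C)[C@](C)(CCB1C2CCCC1CCC2)CCC=C(C)C | intermediate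
12 | (2S,3S)-3-[(3Z)-5-hydroxy-3-methylpent-3-en-1-yl]-N-methoxy-N,2,3,7-tetramethyloct-6-enamide | CON(C)C(=O)[C@@H](C)[C@](C)(CC/C(C)=C\CO)CCC=C(C)C | intermediate
13 | (3S,4S)-4-[(3Z)-5-hydroxy-3-methylpent-3-en-1-yl]-3,4,8-trimethylnon-7-en-2-one | CC(=O)[C@@H](C)[C@](C)(CC/C(C)=C\CO)CCC=C(C)C | intermediate
14 | (2Z,6S,7R)-3,6,7,8-tetramethyl-6-(4-methylpent-3-en-1-yl)nona-2,8-dien-1-ol | C=C(C)[C@@H](C)[C@](C)(CC/C(C)=C\CO)CCC=C(C)C | intermediate
15 | [(2S,3R)-3-methyl-3-{(3S,4R)-3,4,5-trimethyl-3-(4-methylpent-3-en-1-yl)hex-5-en-1-yl}oxiran-2-yl]methanol | C=C(C)[C@@H](C)[C@](C)(CC[C@@]1(C)O[C@H]1CO)CCC=C(C)C | intermediate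
16 | (3R,6S,7R)-3,6,7,8-tetramethyl-6-(4-methylpent-3-en-1-yl)non-8-ene-1,3-diol | C=C(C)[C@@H](C)[C@](C)(CC[C@@](C)(O)CCO)CCC=C(C)C | intermediate
17 | (3R)-3-methyl-5-[(1S,2S)-1,2,3-trimethylcyclohex-3-en-1-yl]pentane-1,3-diol | OCC[C@](C)(O)CC[C@]1(C)CCC=C(C)[C@H]1C | intermediate
18 | (3R)-3-hydroxy-3-methyl-5-[(1S,2S)-1,2,3-trimethylcyclohex-3-en-1-yl]pentanal | O=CC[C@](C)(O)CC[C@]1(C)CCC=C(C)[C@H]1C | intermediate
19 | ethynylmagnesium bromide | C#C[Mg]Br | starting material
20 | (5R)-5-methyl-7-[(1S,2S)-1,2,3-trimethylcyclohex-3-en-1-yl]hept-1-yne-3,5-diol, C3 epimers | C#CC(O)C[C@](C)(O)CC[C@]1(C)CCC=C(C)[C@H]1C | intermediate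
21 | (3R)-3-methyl-5-[(triisopropylsilyl)oxy]-1-[(1S,2S)-1,2,3-trimethylcyclohex-3-en-1-yl]hept-6-yn-3-ol, C5 epimers | C#CC(O[Si](C(C)C)(C(C)C)C(C)C)C[C@](C)(O)CC[C@]1(C)CCC=C(C)[C@H]1C | intermediate
22 | triisopropyl{[(2R)-2-methyl-2-{2-[(1S,2S)-1,2,3-trimethylcyclohex-3-en-1-yl]ethyl}-3,4-dihydro-2H-pyran-4-yl]oxy}silane, C4 epimers | C1=CC(O[Si](C(C)C)(C(C)C)C(C)C)C[C@@](C)(CC[C@]2(C)CCC=C(C)[C@H]2C)O1 | intermediate
23 | dimethyl squarate, 3,4-dimethoxycyclobut-3-ene-1,2-dione | COC1=C(OC)C(=O)C1=O | starting material
24 | 6-lithio derivative of 22 (lithium on the oxygen-bearing alkene carbon C6) | [Li]C1=CC(O[Si](C(C)C)(C(C)C)C(C)C)C[C@@](C)(CC[C@]2(C)CCC=C(C)[C@H]2C)O1 | intermediate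
25 | lithium 2,3-dimethoxy-4-oxo-1-[(2R)-2-methyl-4-[(triisopropylsilyl)oxy]-2-{2-[(1S,2S)-1,2,3-trimethylcyclohex-3-en-1-yl]ethyl}-3,4-dihydro-2H-pyran-6-yl]cyclobut-2-en-1-olate | COC1=C(OC)C(O[Li])(C2=CC(O[Si](C(C)C)(C(C)C)C(C)C)C[C@@](C)(CC[C@]3(C)CCC=C(C)[C@H]3C)O2)C1=O | intermediate
26 | 2,3,4-trimethoxy-4-[(2R)-2-methyl-4-[(triisopropylsilyl)oxy]-2-{2-[(1S,2S)-1,2,3-trimethylcyclohex-3-en-1-yl]ethyl}-3,4-dihydro-2H-pyran-6-yl]cyclobut-2-en-1-one, epimers at the carbinol carbon and at pyran C4 | COC1=C(OC)C(OC)(C2=CC(O[Si](C(C)C)(C(C)C)C(C)C)C[C@@](C)(CC[C@]3(C)CCC=C(C)[C@H]3C)O2)C1=O | intermediate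
27 | (3Z)-2,3,4-trimethoxy-4-[(2R)-2-methyl-4-[(triisopropylsilyl)oxy]-2-{2-[(1S,2S)-1,2,3-trimethylcyclohex-3-en-1-yl]ethyl}-3,4-dihydro-2H-pyran-6-yl]buta-1,3-dien-1-one (dienylketene, pyranyl cis to the ketene-bearing carbon) | O=C=C(OC)/C(OC)=C(OC)\C1=CC(O[Si](C(C)C)(C(C)C)C(C)C)C[C@@](C)(CC[C@]2(C)CCC=C(C)[C@H]2C)O1 | intermediate
28 | (2R)-6,7,8-trimethoxy-2-methyl-4-[(triisopropylsilyl)oxy]-2-{2-[(1S,2S)-1,2,3-trimethylcyclohex-3-en-1-yl]ethyl}-2,3,4,4a-tetrahydro-5H-chromen-5-one | O=C1C(OC)=C(OC)C(OC)=C2O[C@](C)(CC[C@]3(C)CCC=C(C)[C@H]3C)CC(O[Si](C(C)C)(C(C)C)C(C)C)C12 | intermediate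
29 | (2R)-6,7,8-trimethoxy-2-methyl-4-[(triisopropylsilyl)oxy]-2-{2-[(1S,2S)-1,2,3-trimethylcyclohex-3-en-1-yl]ethyl}-3,4-dihydro-2H-chromen-5-ol, C4 epimers | COc1c(O)c2c(c(OC)c1OC)O[C@](C)(CC[C@]1(C)CCC=C(C)[C@H]1C)CC2O[Si](C(C)C)(C(C)C)C(C)C | intermediate
30 | (2R)-6,7,8-trimethoxy-2-methyl-2-{2-[(1S,2S)-1,2,3-trimethylcyclohex-3-en-1-yl]ethyl}-2H-chromen-5-ol | COc1c(O)c2c(c(OC)c1OC)O[C@](C)(CC[C@]1(C)CCC=C(C)[C@H]1C)C=C2 | target

## Step count and least certain steps

Total: 17 steps. Longest linear sequence: 16 steps (steps 1–3 and 5–17, from geraniol 1); step 4 is a one-step side branch.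

**Step 16 (key step).** The likely failure is thermal loss of silanol from the ortho-hydroxybenzylic silyl ether, followed by oligomerisation of the resulting ortho-quinone methide. Air oxidation of the hydroquinone monoether is a second risk. A sluggish ring opening of the methyl ether would force temperatures at which both grow. The fallback keeps the ring expansion but runs it on the triethylsilyl ether, the most widely used substrate class, and methylates O8 afterwards. It sets out from 22, which is lithiated and added to 23 as in step 15.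
- Trapping the alkoxide with Et3SiOTf would give the 4-(triethylsilyloxy)cyclobutenone F1.
- Heating in toluene would give the 8-(triethylsilyloxy)chroman-5-ol F2.
- Ac2O, pyridine and DMAP would give the C5 acetate F3.
- Bu4NF buffered with AcOH at 0 °C should cleave only the aryl silyl ether, giving the C8 phenol F4.
- MeI and K2CO3 in acetone would give the C8 methyl ether F5.
- K2CO3 in MeOH under argon removes the acetate and returns to 29.

**Step 2.** The risks are imperfect enolate geometry, a slow rearrangement of the hindered boron ketene acetal with loss of facial selectivity, and a sense of induction opposite to the one assumed. The fallback is an achiral Ireland–Claisen rearrangement followed by resolution. From 2, LiN(i-Pr)2 and Me3SiCl in THF at −78 °C, then warming, would give the racemic acid F6 of the same relative configuration through the same chair. Acylation of lithiated (S)-4-benzyl-1,3-oxazolidin-2-one with the pivaloyl mixed anhydride gives two diastereomeric imides, which are separated by chromatography. The (2S,3S)-acyl imide F7 is cleaved with LiOH/H2O2 to return to 5.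

**Step 10.** The risks are slow initiation on two hindered alkenes, catalyst deactivation by the 1,3-diol, and ruthenium-hydride-induced migration of the 1,1-disubstituted double bond into the tetrasubstituted position, which would erase C2'. The fallback closes the ring by carbonyl coupling and sets out from 7.
- MeMgBr would give the vinyl ketone F8.
- Buffered mCPBA should epoxidise only the trisubstituted alkene, giving the epoxide F9.
- HIO4 cleaves F9 to the keto aldehyde F10.
- McMurry coupling with TiCl3(DME)1.5 and Zn–Cu in refluxing DME would give the vinylcyclohexene F11.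
- 9-BBN and coupling with 10 as in step 5 would give the allylic alcohol F12.
- Epoxidation as in step 8 would give the epoxy alcohol F13.
- NaAlH2(OCH2CH2OMe)2 as in step 9 returns to 17.

**Step 14.** The risk is slow addition of the hindered tertiary hydroxyl to the tungsten vinylidene, which leaves room for alkyne oligomerisation and decomposition on prolonged irradiation. The fallback is the ynone route and sets out from 20.
- MnO2 would oxidise only the propargylic alcohol, giving the hydroxy ynone F14.
- AgOTf-catalysed 6-endo oxa-Michael closure would give the dihydropyranone F15.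
- Luche reduction (NaBH4, CeCl3·7H2O, MeOH, −78 °C) would give the allylic alcohol F16.
- i-Pr3SiOTf and 2,6-lutidine return to 22.

**Step 15.** The risks are incomplete or unselective deprotonation (competition from the silyl group or the allylic C4–H), attack on 23 by surplus t-BuLi or by its THF cleavage products, double addition to the squarate, and incomplete O-methylation of the hindered alkoxide. The fallback separates the operations and sets out from 22. Lithiation and quenching with Bu3SnCl would give the stannane F17, which can be purified. Tin–lithium exchange with n-BuLi at −78 °C regenerates 24 free of other bases. Addition to 23 and aqueous quench would give the hydroxycyclobutenone F18, and MeI with Ag2O and K2CO3 in MeCN returns to 26.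

## Further compounds

F1 | step 16 | 2,3-dimethoxy-4-[(triethylsilyl)oxy]-4-[(2R)-2-methyl-4-[(triisopropylsilyl)oxy]-2-{2-[(1S,2S)-1,2,3-trimethylcyclohex-3-en-1-yl]ethyl}-3,4-dihydro-2H-pyran-6-yl]cyclobut-2-en-1-one | COC1=C(OC)C(O[Si](CC)(CC)CC)(C2=CC(O[Si](C(C)C)(C(C)C)C(C)C)C[C@@](C)(CC[C@]3(C)CCC=C(C)[C@H]3C)O2)C1=O
F2 | step 16 | (2R)-6,7-dimethoxy-2-methyl-8-[(triethylsilyl)oxy]-4-[(triisopropylsilyl)oxy]-2-{2-[(1S,2S)-1,2,3-trimethylcyclohex-3-en-1-yl]ethyl}-3,4-dihydro-2H-chromen-5-ol | COc1c(O)c2c(c(O[Si](CC)(CC)CC)c1OC)O[C@](C)(CC[C@]1(C)CCC=C(C)[C@H]1C)CC2O[Si](C(C)C)(C(C)C)C(C)C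
F3 | step 16 | C5 acetate of F2 | COc1c(OC(C)=O)c2c(c(O[Si](CC)(CC)CC)c1OC)O[C@](C)(CC[C@]1(C)CCC=C(C)[C@H]1C)CC2O[Si](C(C)C)(C(C)C)C(C)C
F4 | step 16 | (2R)-8-hydroxy-6,7-dimethoxy-2-methyl-4-[(triisopropylsilyl)oxy]-2-{2-[(1S,2S)-1,2,3-trimethylcyclohex-3-en-1-yl]ethyl}-3,4-dihydro-2H-chromen-5-yl acetate | COc1c(OC(C)=O)c2c(c(O)c1OC)O[C@](C)(CC[C@]1(C)CCC=C(C)[C@H]1C)CC2O[Si](C(C)C)(C(C)C)C(C)C
F5 | step 16 | C5 acetate of 29 | COc1c(OC(C)=O)c2c(c(OC)c1OC)O[C@](C)(CC[C@]1(C)CCC=C(C)[C@H]1C)CC2O[Si](C(C)C)(C(C)C)C(C)C
F6 | step 2 | racemic (2S*,3S*)-3-ethenyl-2,3,7-trimethyloct-6-enoic acid (relative configuration as drawn; both enantiomers) | OC(=O)[C@@H](C)[C@](C)(C=C)CCC=C(C)C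
F7 | step 2 | (4S)-4-benzyl-3-[(2S,3S)-3-ethenyl-2,3,7-trimethyloct-6-enoyl]-1,3-oxazolidin-2-one | O=C1OC[C@H](Cc2ccccc2)N1C(=O)[C@@H](C)[C@](C)(C=C)CCC=C(C)C
F8 | step 10 | (3S,4S)-4-ethenyl-3,4,8-trimethylnon-7-en-2-one | CC(=O)[C@@H](C)[C@](C)(C=C)CCC=C(C)C
F9 | step 10 | (3S,4S)-6-(3,3-dimethyloxiran-2-yl)-4-ethenyl-3,4-dimethylhexan-2-one, epoxide epimers | CC(=O)[C@@H](C)[C@](C)(C=C)CCC1OC1(C)C
F10 | step 10 | (4S,5S)-4-ethenyl-4,5-dimethyl-6-oxoheptanal | CC(=O)[C@@H](C)[C@](C)(C=C)CCC=O
F11 | step 10 | (5S,6R)-5-ethenyl-1,5,6-trimethylcyclohex-1-ene | C=C[C@]1(C)CCC=C(C)[C@H]1C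
F12 | step 10 | (2Z)-3-methyl-5-[(1S,2S)-1,2,3-trimethylcyclohex-3-en-1-yl]pent-2-en-1-ol | OC/C=C(/C)CC[C@]1(C)CCC=C(C)[C@H]1C
F13 | step 10 | [(2S,3R)-3-methyl-3-{2-[(1S,2S)-1,2,3-trimethylcyclohex-3-en-1-yl]ethyl}oxiran-2-yl]methanol | OC[C@@H]1O[C@]1(C)CC[C@]2(C)CCC=C(C)[C@H]2C
F14 | step 14 | (5R)-5-hydroxy-5-methyl-7-[(1S,2S)-1,2,3-trimethylcyclohex-3-en-1-yl]hept-1-yn-3-one | C#CC(=O)C[C@](C)(O)CC[C@]1(C)CCC=C(C)[C@H]1C
F15 | step 14 | (2R)-2-methyl-2-{2-[(1S,2S)-1,2,3-trimethylcyclohex-3-en-1-yl]ethyl}-2,3-dihydro-4H-pyran-4-one | O=C1C=CO[C@](C)(CC[C@]2(C)CCC=C(C)[C@H]2C)C1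
F16 | step 14 | (2R)-2-methyl-2-{2-[(1S,2S)-1,2,3-trimethylcyclohex-3-en-1-yl]ethyl}-3,4-dihydro-2H-pyran-4-ol, C4 epimers | OC1C=CO[C@](C)(CC[C@]2(C)CCC=C(C)[C@H]2C)C1
F17 | step 15 | tributyl[(2R)-2-methyl-4-[(triisopropylsilyl)oxy]-2-{2-[(1S,2S)-1,2,3-trimethylcyclohex-3-en-1-yl]ethyl}-3,4-dihydro-2H-pyran-6-yl]stannane | CCCC[Sn](CCCC)(CCCC)C1=CC(O[Si](C(C)C)(C(C)C)C(C)C)C[C@@](C)(CC[C@]2(C)CCC=C(C)[C@H]2C)O1
F18 | step 15 | 4-hydroxy-2,3-dimethoxy-4-[(2R)-2-methyl-4-[(triisopropylsilyl)oxy]-2-{2-[(1S,2S)-1,2,3-trimethylcyclohex-3-en-1-yl]ethyl}-3,4-dihydro-2H-pyran-6-yl]cyclobut-2-en-1-one | COC1=C(OC)C(O)(C2=CC(O[Si](C(C)C)(C(C)C)C(C)C)C[C@@](C)(CC[C@]3(C)CCC=C(C)[C@H]3C)O2)C1=O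
A1 | alternative 1 | (3E)-3-methylpenta-1,3-diene | C=C/C(C)=C/C
A2 | alternative 1 | 2-methylidene-4-(2-methyl-1,3-dioxolan-2-yl)butanal | C=C(C=O)CCC1(C)OCCO1
A3 | alternative 1 | 2,3-dimethyl-1-[2-(2-methyl-1,3-dioxolan-2-yl)ethyl]cyclohex-3-ene-1-carbaldehyde, formyl cis to the C2 methyl, ring configuration as in 30 | CC1(CC[C@]2(C=O)CCC=C(C)[C@H]2C)OCCO1
A4 | alternative 2 | 4,5,6-trimethoxy-3-[(trifluoromethylsulfonyl)oxy]benzyne | COC1=C(OC)C(OC)=C(OS(=O)(=O)C(F)(F)F)C#C1
A5 | alternative 2 | (2E)-3-methyl-5-[(1S,2S)-1,2,3-trimethylcyclohex-3-en-1-yl]pent-2-enal | O=C/C=C(\C)CC[C@]1(C)CCC=C(C)[C@H]1C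
A6 | alternative 2 | (2R)-6,7,8-trimethoxy-2-methyl-2-{2-[(1S,2S)-1,2,3-trimethylcyclohex-3-en-1-yl]ethyl}-2H-chromen-5-yl trifluoromethanesulfonate (forms together with its C2 epimer) | COc1c(OS(=O)(=O)C(F)(F)F)c2c(c(OC)c1OC)O[C@](C)(CC[C@]1(C)CCC=C(C)[C@H]1C)C=C2
A7 | alternative 3 | (1Z,3R)-1-[2-bromo-3,4,5-trimethoxy-6-(methoxymethoxy)phenyl]-3-methyl-5-[(1S,2S)-1,2,3-trimethylcyclohex-3-en-1-yl]pent-1-en-3-ol | COc1c(OCOC)c(/C=C\[C@](C)(O)CC[C@]2(C)CCC=C(C)[C@H]2C)c(Br)c(OC)c1OC
A8 | alternative 3 | (2R)-6,7,8-trimethoxy-5-(methoxymethoxy)-2-methyl-2-{2-[(1S,2S)-1,2,3-trimethylcyclohex-3-en-1-yl]ethyl}-2H-chromene | COc1c(OCOC)c2c(c(OC)c1OC)O[C@](C)(CC[C@]1(C)CCC=C(C)[C@H]1C)C=C2
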